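**Plan**

1. Retrosynthesis: the two ester C–O bonds (angelate at C2, 4-hydroxybenzoate at C6) are cut first. The C7–C8 bond of the seven-membered ring B is cut next, which returns a trans-fused 2-methylcyclohex-2-enone with C6 bonded directly to C8. Then follow C4–isopropyl, C8=C9 (ring-closing metathesis), C5–C6 (aldol), C1–CH3 (cuprate) and C1–allyl.
2. Enabling feature: in ring B the C6 oxygen, the C7 methylene and the C8(CH3)=C9 alkene form a cyclohept-3-en-1-one unit. This is the one-carbon homologue of a cyclohex-2-enone, so inserting C7 between C6 and C8 by a 1,2-alkenyl shift gives the non-conjugated enone regiospecifically.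
3. Forward order: ring A comes from the chiral pool (1). A three-component coupling adds CH3 and the C6–C8 unit, metathesis closes a six-membered ring B, and the ring enlargement (C7 from CH2Br2) converts the hydrindenone into the hydroazulenone. The esters go on last.
4. Stereochemistry: the silyloxy centre of 1 directs the cuprate (C1) and, with the allyl group, the aldol face (C5). The angular methyl directs isopropyl addition (C4) and, after oxidation, hydride addition at C2, which inverts the original silyloxy centre. The C4 hydroxyl delivers hydride to C6. The Z geometry of the angelate comes from angelic acid.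

Key step: step 7

Remark on numbering: text locants follow the daucane skeleton (C1 quaternary ring-fusion carbon with CH3, C2 CH–O, C3 CH2, C4 C(OH)(i-Pr), C5 ring-fusion CH, C6 CH–O, C7 CH2, C8 C(CH3)=, C9 =CH, C10 CH2); ring A is the five-membered ring, ring B the six- or seven-membered ring; compound names use systematic locants.

Assumptions: compounds 1, 4, 15 and 20 are taken as commercial. The carbinol centre C6 formed in step 3 is carried as both epimers in 6, 7, 8 (and is undefined in 10, 11) because it becomes trigonal again in steps 6 and 7.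

**Route**

Step 1
Reactants: 1 (S)-4-((tert-butyldimethylsilyl)oxy)cyclopent-2-en-1-one
Product: 2 (3S,4S)-3-allyl-4-((tert-butyldimethylsilyl)oxy)-1-((trimethylsilyl)oxy)cyclopent-1-ene
Conditions: allylMgBr, CuBr·SMe2, LiCl, TMSCl, THF, −78 °C; Et3N/pentane work-up
Reagents that add atoms: allylmagnesium bromide (C=CC[Mg]Br); chlorotrimethylsilane (C[Si](C)(C)Cl)
Why: Copper-mediated conjugate addition of the allyl group should occur anti to the C4 silyloxy group (general for 4-silyloxycyclopent-2-enones, giving the 3,4-trans product), and chlorotrimethylsilane traps the enolate regiospecifically as the silyl enol ether needed for step 2.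

Step 2
Reactants: 2 (3S,4S)-3-allyl-4-((tert-butyldimethylsilyl)oxy)-1-((trimethylsilyl)oxy)cyclopent-1-ene
Product: 3 (S)-3-allyl-4-((tert-butyldimethylsilyl)oxy)cyclopent-2-en-1-one
Conditions: Pd(OAc)2 (1.05 equiv), MeCN, rt
Reagents that add atoms: none
Why: Saegusa–Ito oxidation: the palladium enolate formed from the silyl enol ether can only undergo β-hydride elimination towards the allyl-bearing carbon, so the enone double bond is re-formed there and the silyloxy stereocentre is untouched.

Step 3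
Reactants: 3 (S)-3-allyl-4-((tert-butyldimethylsilyl)oxy)cyclopent-2-en-1-one; 4 methacrolein
Product: 6 (2S,3R,4S)-3-allyl-4-((tert-butyldimethylsilyl)oxy)-2-(1-hydroxy-2-methylprop-2-en-1-yl)-3-methylcyclopentan-1-one, via lithium enolate 5 (not isolated)
Conditions: Me2CuLi (MeLi, CuBr·SMe2), Et2O, −40 → 0 °C; then 4, THF, −78 °C; AcOH, −78 °C
Reagents that add atoms: lithium dimethylcuprate ([Li+].C[Cu-]C)
Why: Conjugate addition of the methyl cuprate anti to the silyloxy group should set the quaternary carbon C1 (methyl trans to the silyloxy group, allyl cis to it), and the enolate should then add to methacrolein (aldol reaction, three-component coupling) on the face opposite to the cis-disposed allyl and silyloxy groups, placing the C5 substituent trans to the allyl group; the carbinol centre C6 forms without control and is erased in step 6.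

Step 4
Reactants: 6 (2S,3R,4S)-3-allyl-4-((tert-butyldimethylsilyl)oxy)-2-(1-hydroxy-2-methylprop-2-en-1-yl)-3-methylcyclopentan-1-one
Product: 7 (3S,3aR,7aS)-3-((tert-butyldimethylsilyl)oxy)-7-hydroxy-3a,6-dimethyl-2,3,3a,4,7,7a-hexahydro-1H-inden-1-one
Conditions: second-generation Grubbs catalyst (H2IMes)(PCy3)Cl2Ru=CHPh (5 mol %), CH2Cl2, 40 °C
Reagents that add atoms: none
Why: Ring-closing metathesis between the allyl group and the 1,1-disubstituted alkene should close the six-membered ring B with the C8=C9 trisubstituted double bond; the trans ring fusion is already fixed by the trans side chains and no stereocentre is formed.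

Step 5
Reactants: 7 (3S,3aR,7aS)-3-((tert-butyldimethylsilyl)oxy)-7-hydroxy-3a,6-dimethyl-2,3,3a,4,7,7a-hexahydro-1H-inden-1-one
Product: 8 (1R,3S,3aR,7aS)-3-((tert-butyldimethylsilyl)oxy)-1-isopropyl-3a,6-dimethyl-2,3,3a,4,7,7a-hexahydro-1H-indene-1,7-diol
Conditions: i-PrMgCl (3 equiv), CeCl3, THF, −78 → −20 °C; aq NH4Cl
Reagents that add atoms: isopropylmagnesium chloride (CC(C)[Mg]Cl)
Why: Cerium-chloride-promoted Grignard 1,2-addition should suppress enolisation and retro-aldol cleavage of the β-hydroxy ketone, and the isopropyl group should enter from the face of the cyclopentanone opposite to the angular methyl group (the face of H5), giving the tertiary alcohol with OH cis to that methyl group.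

Step 6
Reactants: 8 (1R,3S,3aR,7aS)-3-((tert-butyldimethylsilyl)oxy)-1-isopropyl-3a,6-dimethyl-2,3,3a,4,7,7a-hexahydro-1H-indene-1,7-diol
Product: 9 (1S,3R,3aR,7aR)-1-((tert-butyldimethylsilyl)oxy)-3-hydroxy-3-isopropyl-5,7a-dimethyl-1,2,3,3a,7,7a-hexahydro-4H-inden-4-one
Conditions: Dess–Martin periodinane, pyridine, CH2Cl2, 0 °C → rt
Reagents that add atoms: none
Why: Dess–Martin oxidation converts both epimers of the secondary allylic alcohol into the enone under buffered, non-basic conditions, so the tertiary alcohol, the silyl ether and the epimerisable C5 centre are left alone.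

Step 7
Reactants: 9 (1S,3R,3aR,7aR)-1-((tert-butyldimethylsilyl)oxy)-3-hydroxy-3-isopropyl-5,7a-dimethyl-1,2,3,3a,7,7a-hexahydro-4H-inden-4-one
Product: 13 (1S,3R,3aR,8aR)-1-((tert-butyldimethylsilyl)oxy)-3-hydroxy-3-isopropyl-6,8a-dimethyl-2,3,3a,5,8,8a-hexahydroazulen-4(1H)-one, via dilithium dibromomethyl carbinolate 10 (not isolated), via β-oxido carbenoid 11 (not isolated), via lithium dienolate 12 (not isolated)
Conditions: CH2Br2, lithium 2,2,6,6-tetramethylpiperidide (LiTMP), THF, −95 °C, then add 9; n-BuLi, −95 → −78 °C; AcOH, −95 °C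
Reagents that add atoms: dibromomethane (BrCBr)
Why: Dibromomethyllithium adds 1,2 to the C6 carbonyl of the 2-methylcyclohex-2-enone; bromine–lithium exchange then gives a β-oxido carbenoid in which the C6–C8 bond antiperiplanar to the departing bromide shifts to the carbenoid carbon C7 with loss of LiBr, so the C7–C8 bond forms as C6–C8 breaks and the lithium dienolate 12 of the cyclohept-3-enone results. The closest known reaction type is the β-oxido carbenoid one-carbon ring enlargement of cyclic ketones, a Tiffeneau–Demjanov-type 1,2-shift, which for cyclohex-2-enones is expected to proceed with alkenyl migration. The seven-membered ring is closed by enlargement of ring B from six to seven atoms through a three-centre bridged 1,2-shift, not by an end-to-end cyclisation. No new stereocentre is formed (C6 becomes trigonal, C7 is a methylene), and C5 keeps its configuration because the enolate is generated regiospecifically on the C7 side. The step needs migration of the alkenyl carbon C8 in preference to the alkyl carbon C5, which the higher migratory aptitude of the sp2 carbon (π participation in the bridged transition state) should secure. It also needs α-protonation of the dienolate at C7, which the low-temperature acetic acid quench should secure, keeping C8=C9 out of conjugation.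

Step 8
Reactants: 13 (1S,3R,3aR,8aR)-1-((tert-butyldimethylsilyl)oxy)-3-hydroxy-3-isopropyl-6,8a-dimethyl-2,3,3a,5,8,8a-hexahydroazulen-4(1H)-one
Product: 14 (1S,3R,3aS,4S,8aR)-1-((tert-butyldimethylsilyl)oxy)-3-isopropyl-6,8a-dimethyl-1,2,3,3a,4,5,8,8a-octahydroazulene-3,4-diol
Conditions: Me4NBH(OAc)3, AcOH, MeCN, −30 °C
Reagents that add atoms: none
Why: Evans–Saksena reduction: the acetoxyborohydride bound to the C4 tertiary hydroxyl delivers hydride intramolecularly to the face of the C6 carbonyl on which that hydroxyl lies, which should give the C6 alcohol anti to the C4 hydroxyl (cis to H5) under mildly acidic conditions that do not move the double bond.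

Step 9
Reactants: 14 (1S,3R,3aS,4S,8aR)-1-((tert-butyldimethylsilyl)oxy)-3-isopropyl-6,8a-dimethyl-1,2,3,3a,4,5,8,8a-octahydroazulene-3,4-diol; 15 4-(allyloxy)benzoic acid
Product: 16 (1S,3R,3aS,4S,8aR)-1-((tert-butyldimethylsilyl)oxy)-3-hydroxy-3-isopropyl-6,8a-dimethyl-1,2,3,3a,4,5,8,8a-octahydroazulen-4-yl 4-(allyloxy)benzoate
Conditions: DCC, DMAP (cat.), CH2Cl2, rt
Reagents that add atoms: none
Why: Steglich esterification should acylate only the secondary C6 hydroxyl, since the tertiary C4 hydroxyl is too hindered and C2 is still silylated.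

Step 10
Reactants: 16 (1S,3R,3aS,4S,8aR)-1-((tert-butyldimethylsilyl)oxy)-3-hydroxy-3-isopropyl-6,8a-dimethyl-1,2,3,3a,4,5,8,8a-octahydroazulen-4-yl 4-(allyloxy)benzoate
Product: 17 (1S,3R,3aS,4S,8aR)-1,3-dihydroxy-3-isopropyl-6,8a-dimethyl-1,2,3,3a,4,5,8,8a-octahydroazulen-4-yl 4-(allyloxy)benzoate
Conditions: HF·pyridine, pyridine, THF, 0 °C → rt
Reagents that add atoms: none
Why: Fluoride-mediated cleavage of the secondary silyl ether with buffered HF·pyridine leaves the ester, the allyl aryl ether and the tertiary alcohol intact.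

Step 11
Reactants: 17 (1S,3R,3aS,4S,8aR)-1,3-dihydroxy-3-isopropyl-6,8a-dimethyl-1,2,3,3a,4,5,8,8a-octahydroazulen-4-yl 4-(allyloxy)benzoate
Product: 18 (3R,3aS,4S,8aR)-3-hydroxy-3-isopropyl-6,8a-dimethyl-1-oxo-1,2,3,3a,4,5,8,8a-octahydroazulen-4-yl 4-(allyloxy)benzoate
Conditions: Dess–Martin periodinane, pyridine, CH2Cl2, 0 °C
Reagents that add atoms: none
Why: Dess–Martin oxidation of the only secondary alcohol gives the C2 ketone; the tertiary alcohol cannot be oxidised and the adjacent carbon C1 is quaternary, so nothing can epimerise.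

Step 12
Reactants: 18 (3R,3aS,4S,8aR)-3-hydroxy-3-isopropyl-6,8a-dimethyl-1-oxo-1,2,3,3a,4,5,8,8a-octahydroazulen-4-yl 4-(allyloxy)benzoate
Product: 19 (1R,3R,3aS,4S,8aR)-1,3-dihydroxy-3-isopropyl-6,8a-dimethyl-1,2,3,3a,4,5,8,8a-octahydroazulen-4-yl 4-(allyloxy)benzoate
Conditions: NaBH4, MeOH, −20 °C
Reagents that add atoms: none
Why: Borohydride reduction of the cyclopentanone should occur from the face opposite to the adjacent angular methyl group (as in 17-oxo steroids), giving the C2 alcohol cis to that methyl group and to the C4 hydroxyl, i.e. the inverted configuration needed in the target; the ester is not reduced at this temperature.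

Step 13
Reactants: 19 (1R,3R,3aS,4S,8aR)-1,3-dihydroxy-3-isopropyl-6,8a-dimethyl-1,2,3,3a,4,5,8,8a-octahydroazulen-4-yl 4-(allyloxy)benzoate; 20 angelic acid
Product: 22 (1R,3R,3aS,4S,8aR)-3-hydroxy-3-isopropyl-6,8a-dimethyl-1-(((Z)-2-methylbut-2-enoyl)oxy)-1,2,3,3a,4,5,8,8a-octahydroazulen-4-yl 4-(allyloxy)benzoate, via angelic 2,4,6-trichlorobenzoic anhydride 21 (not isolated)
Conditions: 20, 2,4,6-trichlorobenzoyl chloride, Et3N, toluene, rt; then 19, 80 °C
Reagents that add atoms: none
Why: Yamaguchi esterification through the mixed anhydride, run without a nucleophilic catalyst, should acylate the secondary C2 hydroxyl while keeping the Z geometry of the angelate (angelates isomerise to tiglates under carbodiimide/DMAP conditions); the tertiary alcohol does not react.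

Step 14
Reactants: 22 (1R,3R,3aS,4S,8aR)-3-hydroxy-3-isopropyl-6,8a-dimethyl-1-(((Z)-2-methylbut-2-enoyl)oxy)-1,2,3,3a,4,5,8,8a-octahydroazulen-4-yl 4-(allyloxy)benzoate
Product: 23 (1R,3R,3aS,4S,8aR)-3-hydroxy-3-isopropyl-6,8a-dimethyl-1-(((Z)-2-methylbut-2-enoyl)oxy)-1,2,3,3a,4,5,8,8a-octahydroazulen-4-yl 4-hydroxybenzoate
Conditions: Pd(PPh3)4 (5 mol %), morpholine, THF, rt
Reagents that add atoms: none
Why: Tsuji–Trost deallylation: zerovalent palladium ionises the allyl aryl ether and morpholine captures the allyl group, freeing the phenol under neutral conditions that touch neither ester nor the angelate double bond.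

**Compound list**

1 | (S)-4-((tert-butyldimethylsilyl)oxy)cyclopent-2-en-1-one | CC(C)(C)[Si](C)(C)O[C@H]1CC(=O)C=C1 | starting material
2 | (3S,4S)-3-allyl-4-((tert-butyldimethylsilyl)oxy)-1-((trimethylsilyl)oxy)cyclopent-1-ene | CC(C)(C)[Si](C)(C)O[C@H]1CC(O[Si](C)(C)C)=C[C@@H]1CC=C | intermediate
3 | (S)-3-allyl-4-((tert-butyldimethylsilyl)oxy)cyclopent-2-en-1-one | CC(C)(C)[Si](C)(C)O[C@H]1CC(=O)C=C1CC=C | intermediate
4 | methacrolein (2-methylprop-2-enal) | CC(=C)C=O | starting material
5 | lithium enolate of 3-allyl-4-((tert-butyldimethylsilyl)oxy)-3-methylcyclopentan-1-one (methyl trans to the silyloxy group; not isolated) | CC(C)(C)[Si](C)(C)O[C@H]1CC(O[Li])=C[C@@]1(C)CC=C | intermediate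
6 | (2S,3R,4S)-3-allyl-4-((tert-butyldimethylsilyl)oxy)-2-(1-hydroxy-2-methylprop-2-en-1-yl)-3-methylcyclopentan-1-one (both carbinol epimers) | CC(C)(C)[Si](C)(C)O[C@H]1CC(=O)[C@H](C(O)C(C)=C)[C@@]1(C)CC=C | intermediate
7 | (3S,3aR,7aS)-3-((tert-butyldimethylsilyl)oxy)-7-hydroxy-3a,6-dimethyl-2,3,3a,4,7,7a-hexahydro-1H-inden-1-one (trans-fused; both C7 epimers) | CC(C)(C)[Si](C)(C)O[C@H]1CC(=O)[C@@H]2C(O)C(C)=CC[C@]21C | intermediate
8 | (1R,3S,3aR,7aS)-3-((tert-butyldimethylsilyl)oxy)-1-isopropyl-3a,6-dimethyl-2,3,3a,4,7,7a-hexahydro-1H-indene-1,7-diol (both C7 epimers) | CC(C)(C)[Si](C)(C)O[C@H]1C[C@@](O)(C(C)C)[C@@H]2C(O)C(C)=CC[C@]21C | intermediate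
9 | (1S,3R,3aR,7aR)-1-((tert-butyldimethylsilyl)oxy)-3-hydroxy-3-isopropyl-5,7a-dimethyl-1,2,3,3a,7,7a-hexahydro-4H-inden-4-one | CC(C)(C)[Si](C)(C)O[C@H]1C[C@@](O)(C(C)C)[C@@H]2C(=O)C(C)=CC[C@]21C | intermediate
10 | dilithium dibromomethyl carbinolate (LiCHBr2 adduct at the ring-B carbonyl of 9, both hydroxyls as lithium alkoxides; not isolated) | CC(C)(C)[Si](C)(C)O[C@H]1C[C@@](O[Li])(C(C)C)[C@@H]2C(O[Li])(C(Br)Br)C(C)=CC[C@]21C | intermediate
11 | β-oxido carbenoid (bromo(lithio)methyl carbinolate; not isolated) | CC(C)(C)[Si](C)(C)O[C@H]1C[C@@](O[Li])(C(C)C)[C@@H]2C(O[Li])(C([Li])Br)C(C)=CC[C@]21C | intermediate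
12 | lithium dienolate of 13 (C6–C7 enolate, tertiary lithium alkoxide; not isolated) | CC(C)(C)[Si](C)(C)O[C@H]1C[C@@](O[Li])(C(C)C)[C@@H]2C(O[Li])=CC(C)=CC[C@]21C | intermediate
13 | (1S,3R,3aR,8aR)-1-((tert-butyldimethylsilyl)oxy)-3-hydroxy-3-isopropyl-6,8a-dimethyl-2,3,3a,5,8,8a-hexahydroazulen-4(1H)-one | CC(C)(C)[Si](C)(C)O[C@H]1C[C@@](O)(C(C)C)[C@@H]2C(=O)CC(C)=CC[C@]21C | intermediate
14 | (1S,3R,3aS,4S,8aR)-1-((tert-butyldimethylsilyl)oxy)-3-isopropyl-6,8a-dimethyl-1,2,3,3a,4,5,8,8a-octahydroazulene-3,4-diol | CC(C)(C)[Si](C)(C)O[C@H]1C[C@@](O)(C(C)C)[C@@H]2[C@@H](O)CC(C)=CC[C@]21C | intermediate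
15 | 4-(allyloxy)benzoic acid | C=CCOc1ccc(cc1)C(=O)O | starting material
16 | (1S,3R,3aS,4S,8aR)-1-((tert-butyldimethylsilyl)oxy)-3-hydroxy-3-isopropyl-6,8a-dimethyl-1,2,3,3a,4,5,8,8a-octahydroazulen-4-yl 4-(allyloxy)benzoate | CC(C)(C)[Si](C)(C)O[C@H]1C[C@@](O)(C(C)C)[C@@H]2[C@@H](OC(=O)c3ccc(OCC=C)cc3)CC(C)=CC[C@]21C | intermediate
17 | (1S,3R,3aS,4S,8aR)-1,3-dihydroxy-3-isopropyl-6,8a-dimethyl-1,2,3,3a,4,5,8,8a-octahydroazulen-4-yl 4-(allyloxy)benzoate | O[C@H]1C[C@@](O)(C(C)C)[C@@H]2[C@@H](OC(=O)c3ccc(OCC=C)cc3)CC(C)=CC[C@]21C | intermediate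
18 | (3R,3aS,4S,8aR)-3-hydroxy-3-isopropyl-6,8a-dimethyl-1-oxo-1,2,3,3a,4,5,8,8a-octahydroazulen-4-yl 4-(allyloxy)benzoate | O=C1C[C@@](O)(C(C)C)[C@@H]2[C@@H](OC(=O)c3ccc(OCC=C)cc3)CC(C)=CC[C@]21C | intermediate
19 | (1R,3R,3aS,4S,8aR)-1,3-dihydroxy-3-isopropyl-6,8a-dimethyl-1,2,3,3a,4,5,8,8a-octahydroazulen-4-yl 4-(allyloxy)benzoate | O[C@@H]1C[C@@](O)(C(C)C)[C@@H]2[C@@H](OC(=O)c3ccc(OCC=C)cc3)CC(C)=CC[C@]21C | intermediate
20 | angelic acid ((Z)-2-methylbut-2-enoic acid) | C/C=C(/C)C(=O)O | starting material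
21 | angelic 2,4,6-trichlorobenzoic anhydride (not isolated) | C/C=C(/C)C(=O)OC(=O)c1c(Cl)cc(Cl)cc1Cl | intermediate
22 | (1R,3R,3aS,4S,8aR)-3-hydroxy-3-isopropyl-6,8a-dimethyl-1-(((Z)-2-methylbut-2-enoyl)oxy)-1,2,3,3a,4,5,8,8a-octahydroazulen-4-yl 4-(allyloxy)benzoate | C/C=C(/C)C(=O)O[C@@H]1C[C@@](O)(C(C)C)[C@@H]2[C@@H](OC(=O)c3ccc(OCC=C)cc3)CC(C)=CC[C@]21C | intermediate
23 | (1R,3R,3aS,4S,8aR)-3-hydroxy-3-isopropyl-6,8a-dimethyl-1-(((Z)-2-methylbut-2-enoyl)oxy)-1,2,3,3a,4,5,8,8a-octahydroazulen-4-yl 4-hydroxybenzoate (CNP0188626.1) | C/C=C(/C)C(=O)O[C@@H]1C[C@@](O)(C(C)C)[C@@H]2[C@@H](OC(=O)c3ccc(O)cc3)CC(C)=CC[C@]21C | target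

**Summary**

Total step count: 14. Longest linear sequence: 14 steps (1 → 23); 4, 15 and 20 enter as commercial reagents.

**Steps most likely to fail, with fallbacks**

Step 7 (key step). What may go wrong: deprotonation or retro-aldol cleavage of the β-alkoxide instead of 1,2-addition at the hindered C6 carbonyl, migration of the alkyl carbon C5 instead of the alkenyl carbon C8, or drift of the C8=C9 double bond into conjugation during the quench. The fallback sets out from 3 and builds the seven-membered ring directly. Conjugate addition of lithium dimethylcuprate to 3 and trapping of the enolate with 3-methylbut-3-enal would give the homologous aldol adduct (2S,3R,4S)-3-allyl-4-((tert-butyldimethylsilyl)oxy)-2-(1-hydroxy-3-methylbut-3-en-1-yl)-3-methylcyclopentan-1-one F1. Ring-closing metathesis with the same ruthenium catalyst would close ring B at C8=C9 to give (3S,3aR,8aS)-3-((tert-butyldimethylsilyl)oxy)-8-hydroxy-3a,6-dimethyl-3,3a,4,7,8,8a-hexahydroazulen-1(2H)-one F2. Addition of i-PrMgCl/CeCl3 would give (1S,3R,3aS,8aR)-1-((tert-butyldimethylsilyl)oxy)-3-isopropyl-6,8a-dimethyl-1,2,3,3a,4,5,8,8a-octahydroazulene-3,4-diol F3 as the C6-epimeric mixture. Dess–Martin oxidation of its secondary alcohol would bring the sequence back to the route at 13.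

Step 5. What may go wrong: enolisation or β-hydride reduction of the hindered ketone by the isopropyl Grignard reagent, retro-aldol cleavage of the magnesium aldolate, or addition from the face of the angular methyl group. The fallback sets out from 7. Isopropenylmagnesium bromide with CeCl3 (a smaller sp2 nucleophile without β-hydrogens to transfer) would give (1S,3S,3aR,7aS)-3-((tert-butyldimethylsilyl)oxy)-3a,6-dimethyl-1-(prop-1-en-2-yl)-2,3,3a,4,7,7a-hexahydro-1H-indene-1,7-diol F4. Hydrogenation with RhCl(PPh3)3 and H2, which should reduce the 1,1-disubstituted alkene and leave the trisubstituted ring alkene, would return to the route at 8.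

Step 13. What may go wrong: slow acylation of the neopentyl-type C2 hydroxyl and Z-to-E isomerisation of the angelate during the heated esterification. The fallback sets out from 19 and builds the Z-alkene on the molecule. Steglich esterification of 19 with 2-(bis(2,2,2-trifluoroethoxy)phosphoryl)propanoic acid would give (1R,3R,3aS,4S,8aR)-1-((2-(bis(2,2,2-trifluoroethoxy)phosphoryl)propanoyl)oxy)-3-hydroxy-3-isopropyl-6,8a-dimethyl-1,2,3,3a,4,5,8,8a-octahydroazulen-4-yl 4-(allyloxy)benzoate F5. Still–Gennari olefination of F5 with acetaldehyde (KHMDS, 18-crown-6, THF, −78 °C), which is Z-selective, would return to the route at 22.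

**Further compounds**

F1 | step 7 | (2S,3R,4S)-3-allyl-4-((tert-butyldimethylsilyl)oxy)-2-(1-hydroxy-3-methylbut-3-en-1-yl)-3-methylcyclopentan-1-one (carbinol epimers) | CC(C)(C)[Si](C)(C)O[C@H]1CC(=O)[C@H](C(O)CC(C)=C)[C@@]1(C)CC=C
F2 | step 7 | (3S,3aR,8aS)-3-((tert-butyldimethylsilyl)oxy)-8-hydroxy-3a,6-dimethyl-3,3a,4,7,8,8a-hexahydroazulen-1(2H)-one (C8 epimers) | CC(C)(C)[Si](C)(C)O[C@H]1CC(=O)[C@@H]2C(O)CC(C)=CC[C@]21C
F3 | step 7 | (1S,3R,3aS,8aR)-1-((tert-butyldimethylsilyl)oxy)-3-isopropyl-6,8a-dimethyl-1,2,3,3a,4,5,8,8a-octahydroazulene-3,4-diol (C4 epimers) | CC(C)(C)[Si](C)(C)O[C@H]1C[C@@](O)(C(C)C)[C@@H]2C(O)CC(C)=CC[C@]21C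
F4 | step 5 | (1S,3S,3aR,7aS)-3-((tert-butyldimethylsilyl)oxy)-3a,6-dimethyl-1-(prop-1-en-2-yl)-2,3,3a,4,7,7a-hexahydro-1H-indene-1,7-diol (C7 epimers) | CC(C)(C)[Si](C)(C)O[C@H]1C[C@@](O)(C(C)=C)[C@@H]2C(O)C(C)=CC[C@]21C
F5 | step 13 | (1R,3R,3aS,4S,8aR)-1-((2-(bis(2,2,2-trifluoroethoxy)phosphoryl)propanoyl)oxy)-3-hydroxy-3-isopropyl-6,8a-dimethyl-1,2,3,3a,4,5,8,8a-octahydroazulen-4-yl 4-(allyloxy)benzoate | CC(C(=O)O[C@@H]1C[C@@](O)(C(C)C)[C@@H]2[C@@H](OC(=O)c3ccc(OCC=C)cc3)CC(C)=CC[C@]21C)P(=O)(OCC(F)(F)F)OCC(F)(F)F
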